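**Strategy.** The cyclohexane ring (C1 methyl-bearing oxirane carbon, C2 ketone, C3 angeloyloxy carbon, C4, C5, C6) is closed last at C3–C4 by a Lewis-acid carbonyl-ene cyclisation of an acyclic (3Z,6Z)-trienal. The step exploits the trans C3–O/C4–C7(=CH2) homoallylic alcohol motif: in one operation it forms the carbocycle, sets C3 and C4 and creates the exocyclic methylene from the C7 methyl. The only purchased ring stereocentre, a C2 carbinol from L-threonate, relays C3/C4 in the ene step, then directs the C1–C6 epoxidation and is finally oxidised to the ketone. The precursor is assembled by two Z-selective Wittig reactions of α-silyloxy methyl ketones.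

Key step: step 14

Remarks on the chemistry:
- Locants follow the target and are kept for the acyclic precursors. Ring: C1 (C–CH3, oxirane), C2 (C=O), C3 (CH–O-angeloyl), C4 (CH bearing the side chain), C5 (CH2), C6 (oxirane CH). Side chain: C7 (carbon of C=CH2), C8 (CH–O-angeloyl), C9 (CH2), C10 (oxirane CH), C11 (CMe2).
- Both oxiranes are introduced after the carbocycle, because trisubstituted epoxides are not expected to survive Me2AlCl.
- Ester 1 (from L-ascorbic acid), glycidate 12, the alkenyl Grignard reagent, angelic acid and the D-fructose-derived Shi ketone are assumed to be purchased.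
- TBS = tert-butyldimethylsilyl, TES = triethylsilyl.

**Route**

Step 1
Reactants: 1 methyl 3,4-O-isopropylidene-L-threonate
Product: 2 methyl (2R)-2-(tert-butyldimethylsilyloxy)-2-[(4S)-2,2-dimethyl-1,3-dioxolan-4-yl]acetate
Conditions: TBSCl, imidazole, DMF, rt
Reagents that add atoms: tert-butyldimethylsilyl chloride, CC(C)(C)[Si](C)(C)Cl
Why: Imidazole-promoted silyl ether formation at the only free hydroxyl; no stereocentre is touched.

Step 2
Reactants: 2 methyl (2R)-2-(tert-butyldimethylsilyloxy)-2-[(4S)-2,2-dimethyl-1,3-dioxolan-4-yl]acetate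
Product: 4 (1R)-1-(tert-butyldimethylsilyloxy)-1-[(4S)-2,2-dimethyl-1,3-dioxolan-4-yl]propan-2-one, via Weinreb amide 3 (not isolated)
Conditions: MeNHOMe·HCl, iPrMgCl, THF, −20 °C; then MeMgBr, −20 to 0 °C; aq. NH4Cl
Reagents that add atoms: methylmagnesium bromide, C[Mg]Br
Why: One-pot Weinreb ketone synthesis: the magnesium amide of MeNHOMe turns the ester into amide 3, whose chelated tetrahedral adduct with MeMgBr collapses only on work-up, so over-addition and epimerisation of the α-silyloxy centre should be avoided.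

Step 3
Reactants: 5 (3-bromopropoxy)(tert-butyl)dimethylsilane
Product: 6 [3-(tert-butyldimethylsilyloxy)propyl]triphenylphosphonium bromide
Conditions: PPh3, MeCN, reflux
Reagents that add atoms: triphenylphosphine, c1ccc(cc1)P(c1ccccc1)c1ccccc1
Why: SN2 quaternisation of the phosphine by the primary bromide (phosphonium salt formation).

Step 4
Reactants: 6 [3-(tert-butyldimethylsilyloxy)propyl]triphenylphosphonium bromide; 4 (1R)-1-(tert-butyldimethylsilyloxy)-1-[(4S)-2,2-dimethyl-1,3-dioxolan-4-yl]propan-2-one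
Product: 8 (4S)-4-[(1S,2Z)-1,5-bis(tert-butyldimethylsilyloxy)-2-methylpent-2-en-1-yl]-2,2-dimethyl-1,3-dioxolane, via ylide 7 (not isolated)
Conditions: 6, KN(SiMe3)2, THF, −78 to 0 °C; then 4, −78 °C to rt
Reagents that add atoms: none
Why: Wittig olefination of an α-silyloxy methyl ketone with a salt-free unstabilised ylide, a combination known to place the oxygenated carbon cis to the incoming chain, should give the (Z)-trisubstituted C1=C6 alkene without enolising the ketone.

Step 5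
Reactants: 8 (4S)-4-[(1S,2Z)-1,5-bis(tert-butyldimethylsilyloxy)-2-methylpent-2-en-1-yl]-2,2-dimethyl-1,3-dioxolane
Product: 9 (3Z,5S)-5-(tert-butyldimethylsilyloxy)-5-[(4S)-2,2-dimethyl-1,3-dioxolan-4-yl]-4-methylpent-3-en-1-ol
Conditions: HF·pyridine, pyridine, THF, 0 °C
Reagents that add atoms: none
Why: Buffered fluoride desilylation discriminates sterically, so the primary TBS ether should be cleaved while the hindered secondary allylic TBS ether and the acetonide remain.

Step 6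
Reactants: 9 (3Z,5S)-5-(tert-butyldimethylsilyloxy)-5-[(4S)-2,2-dimethyl-1,3-dioxolan-4-yl]-4-methylpent-3-en-1-ol
Product: 10 (4S)-4-[(1S,2Z)-1-(tert-butyldimethylsilyloxy)-5-iodo-2-methylpent-2-en-1-yl]-2,2-dimethyl-1,3-dioxolane
Conditions: I2, PPh3, imidazole, CH2Cl2, 0 °C
Reagents that add atoms: iodine, II
Why: Appel iodination of the primary alcohol by SN2 displacement of the oxyphosphonium ion; imidazole buffers the acetonide.

Step 7
Reactants: 10 (4S)-4-[(1S,2Z)-1-(tert-butyldimethylsilyloxy)-5-iodo-2-methylpent-2-en-1-yl]-2,2-dimethyl-1,3-dioxolane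
Product: 11 {(3Z,5S)-5-(tert-butyldimethylsilyloxy)-5-[(4S)-2,2-dimethyl-1,3-dioxolan-4-yl]-4-methylpent-3-en-1-yl}triphenylphosphonium iodide
Conditions: PPh3, iPr2NEt (cat.), MeCN, 75 °C
Reagents that add atoms: triphenylphosphine, c1ccc(cc1)P(c1ccccc1)c1ccccc1
Why: SN2 quaternisation of the phosphine by the primary homoallylic iodide gives the second Wittig salt and leaves the (Z)-alkene untouched.

Step 8
Reactants: 12 methyl (2S)-oxirane-2-carboxylate
Product: 13 methyl (2S)-2-hydroxy-5-methylhex-4-enoate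
Conditions: (2-methylprop-1-enyl)MgBr, CuI (10 mol%), THF, −40 °C; aq. NH4Cl
Reagents that add atoms: (2-methylprop-1-en-1-yl)magnesium bromide, CC(C)=C[Mg]Br
Why: Copper-catalysed SN2 opening of the epoxide at its CH2 terminus by the alkenyl Grignard reagent outruns ester addition at low temperature and does not touch the C8 stereocentre.

Step 9
Reactants: 13 methyl (2S)-2-hydroxy-5-methylhex-4-enoate
Product: 14 methyl (2S)-5-methyl-2-(triethylsilyloxy)hex-4-enoate
Conditions: TESCl, imidazole, CH2Cl2, 0 °C to rt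
Reagents that add atoms: chlorotriethylsilane, CC[Si](CC)(CC)Cl
Why: Imidazole-promoted silylation; the TES group is chosen so that it falls later together with the acetonide.

Step 10
Reactants: 14 methyl (2S)-5-methyl-2-(triethylsilyloxy)hex-4-enoate
Product: 16 (3S)-6-methyl-3-(triethylsilyloxy)hept-5-en-2-one, via Weinreb amide 15 (not isolated)
Conditions: MeNHOMe·HCl, iPrMgCl, THF, −20 °C; then MeMgBr, −20 to 0 °C; aq. NH4Cl
Reagents that add atoms: methylmagnesium bromide, C[Mg]Br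
Why: One-pot Weinreb ketone synthesis as in step 2, the chelated adduct of amide 15 preventing over-addition and epimerisation.

Step 11
Reactants: 11 {(3Z,5S)-5-(tert-butyldimethylsilyloxy)-5-[(4S)-2,2-dimethyl-1,3-dioxolan-4-yl]-4-methylpent-3-en-1-yl}triphenylphosphonium iodide; 16 (3S)-6-methyl-3-(triethylsilyloxy)hept-5-en-2-one
Product: 18 (4S)-4-[(1S,2Z,5Z,7S)-1-(tert-butyldimethylsilyloxy)-2,6,10-trimethyl-7-(triethylsilyloxy)undeca-2,5,9-trien-1-yl]-2,2-dimethyl-1,3-dioxolane, via ylide 17 (not isolated)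
Conditions: 11, KN(SiMe3)2, THF, −78 °C; then 16, −78 °C to rt
Reagents that add atoms: none
Why: A second Wittig olefination of an α-silyloxy methyl ketone with an unstabilised homoallylic ylide should, by the same α-oxygen effect, give the (Z)-C4=C7 alkene (C8 cis to C5) and complete the (Z,Z)-skipped diene.

Step 12
Reactants: 18 (4S)-4-[(1S,2Z,5Z,7S)-1-(tert-butyldimethylsilyloxy)-2,6,10-trimethyl-7-(triethylsilyloxy)undeca-2,5,9-trien-1-yl]-2,2-dimethyl-1,3-dioxolane
Product: 19 (2S,3S,4Z,7Z,9S)-3-(tert-butyldimethylsilyloxy)-4,8,12-trimethyltrideca-4,7,11-triene-1,2,9-triol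
Conditions: AcOH–THF–H2O (3:1:1), 35 °C
Reagents that add atoms: none
Why: Mild aqueous acid hydrolysis cleaves the terminal acetonide and the TES ether in one operation, whereas the hindered secondary TBS ether is expected to survive.

Step 13
Reactants: 19 (2S,3S,4Z,7Z,9S)-3-(tert-butyldimethylsilyloxy)-4,8,12-trimethyltrideca-4,7,11-triene-1,2,9-triol
Product: 20 (2S,3Z,6Z,8S)-2-(tert-butyldimethylsilyloxy)-8-hydroxy-3,7,11-trimethyldodeca-3,6,10-trienal
Conditions: NaIO4, THF–pH 7 buffer, 0 °C; crude product used at once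
Reagents that add atoms: none
Why: Periodate glycol cleavage (Malaprade reaction) of the terminal 1,2-diol unmasks the C3 aldehyde under neutral conditions that leave the C8 hydroxyl, the silyl ether and the C2 configuration alone.

Step 14
Reactants: 20 (2S,3Z,6Z,8S)-2-(tert-butyldimethylsilyloxy)-8-hydroxy-3,7,11-trimethyldodeca-3,6,10-trienal
Product: 21 (1S,2S,6S)-2-(tert-butyldimethylsilyloxy)-6-[(3S)-3-hydroxy-6-methylhepta-1,5-dien-2-yl]-3-methylcyclohex-3-en-1-ol
Conditions: Me2AlCl (3 equiv), CH2Cl2, −78 to −40 °C; then cold 1 M HCl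
Reagents that add atoms: none
Why: Me2AlCl first turns the C8 hydroxyl into an aluminium alkoxide and then activates the aldehyde, whereupon the C4=C7 alkene adds through C4 to the carbonyl carbon C3 while a hydrogen of the C7 methyl passes to the carbonyl oxygen in a six-membered, largely concerted ene transition state that leaves the C7=CH2 group and the C3 alkoxide. The closest known reaction type is the Lewis-acid-promoted intramolecular carbonyl-ene cyclisation of 6-alkenals to 2-isopropenylcyclohexanols (citronellal to isopulegol). The cyclohexene ring closes by C3–C4 bond formation in a 6-exo mode with respect to both π systems (the carbonyl oxygen and C7 stay outside the ring), the (Z)-C1=C6 alkene holding the two ends together. C3 and C4 are set in a chair-like transition state with O–Al and the alkene both equatorial (trans C3–O/C4–C7), and their absolute sense is relayed from C2, whose silyloxy group sits pseudo-equatorial and antiperiplanar to the forming bond, giving the all-trans C2/C3/C4 array; the C8 centre is matched, its C8–C9 bond lying anti to the attacked alkene face in the A(1,3)-minimised rotamer. The step needs hydrogen transfer from the C7 methyl and not from C8–H, which the (Z)-C4=C7 geometry secures by placing the methyl trans to the tether, where the equatorial oxygen can reach it, and by locking C8–H in the olefin plane through A(1,3) strain; the C10=C11 alkene cannot compete because it would need a ten- or eleven-membered ring. Me2AlCl also scavenges protons, which should suppress chloride capture and isomerisation of the skipped diene.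

Step 15
Reactants: 21 (1S,2S,6S)-2-(tert-butyldimethylsilyloxy)-6-[(3S)-3-hydroxy-6-methylhepta-1,5-dien-2-yl]-3-methylcyclohex-3-en-1-ol
Product: 22 (1S,2S,6S)-2-(tert-butyldimethylsilyloxy)-3-methyl-6-[(3S)-6-methyl-3-{[(2Z)-2-methylbut-2-enoyl]oxy}hepta-1,5-dien-2-yl]cyclohex-3-en-1-yl (2Z)-2-methylbut-2-enoate
Conditions: angelic acid, 2,4,6-trichlorobenzoyl chloride, Et3N, toluene, rt; then 21, 80 °C
Reagents that add atoms: angelic acid, C/C=C(/C)C(=O)O
Why: Yamaguchi-type esterification through the angelic 2,4,6-trichlorobenzoic mixed anhydride, run without a nucleophilic catalyst so that the (Z)-acyl group is not isomerised to the tiglate, should acylate both secondary hydroxyls (C3 and C8).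

Step 16
Reactants: 22 (1S,2S,6S)-2-(tert-butyldimethylsilyloxy)-3-methyl-6-[(3S)-6-methyl-3-{[(2Z)-2-methylbut-2-enoyl]oxy}hepta-1,5-dien-2-yl]cyclohex-3-en-1-yl (2Z)-2-methylbut-2-enoate
Product: 23 (1S,2S,6S)-2-hydroxy-3-methyl-6-[(3S)-6-methyl-3-{[(2Z)-2-methylbut-2-enoyl]oxy}hepta-1,5-dien-2-yl]cyclohex-3-en-1-yl (2Z)-2-methylbut-2-enoate
Conditions: HF·pyridine, pyridine, THF, 0 °C to rt
Reagents that add atoms: none
Why: Fluoride desilylation under buffered, non-basic conditions frees the C2 hydroxyl without acyl migration from C3.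

Step 17
Reactants: 23 (1S,2S,6S)-2-hydroxy-3-methyl-6-[(3S)-6-methyl-3-{[(2Z)-2-methylbut-2-enoyl]oxy}hepta-1,5-dien-2-yl]cyclohex-3-en-1-yl (2Z)-2-methylbut-2-enoate
Product: 24 (1R,2R,3S,4S,6S)-2-hydroxy-1-methyl-4-[(3S)-6-methyl-3-{[(2Z)-2-methylbut-2-enoyl]oxy}hepta-1,5-dien-2-yl]-7-oxabicyclo[4.1.0]heptan-3-yl (2Z)-2-methylbut-2-enoate
Conditions: VO(acac)2 (5 mol%), t-BuOOH, CH2Cl2, 0 °C to rt
Reagents that add atoms: tert-butyl hydroperoxide, CC(C)(C)OO
Why: Hydroxyl-directed epoxidation: the vanadium alkoxide of the C2 allylic alcohol delivers the peroxide oxygen to C1=C6 on its own face, so the oxirane forms cis to C2–OH and thereby cis to the C4 side chain (C1 and C6 set), while the isolated and the electron-poor alkenes are not attacked.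

Step 18
Reactants: 24 (1R,2R,3S,4S,6S)-2-hydroxy-1-methyl-4-[(3S)-6-methyl-3-{[(2Z)-2-methylbut-2-enoyl]oxy}hepta-1,5-dien-2-yl]-7-oxabicyclo[4.1.0]heptan-3-yl (2Z)-2-methylbut-2-enoate
Product: 25 (1R,2R,3S,4S,6S)-4-[(3S)-4-[(2R)-3,3-dimethyloxiran-2-yl]-3-{[(2Z)-2-methylbut-2-enoyl]oxy}but-1-en-2-yl]-2-hydroxy-1-methyl-7-oxabicyclo[4.1.0]heptan-3-yl (2Z)-2-methylbut-2-enoate
Conditions: D-fructose-derived Shi ketone (30 mol%), KHSO5 (Oxone), K2CO3, Bu4NHSO4, MeCN–CH2(OMe)2–aq. Na2B4O7/Na2EDTA buffer, 0 °C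
Reagents that add atoms: potassium peroxymonosulfate, OOS(=O)(=O)[O-].[K+]
Why: Shi asymmetric epoxidation: the chiral dioxirane should attack the unhindered trisubstituted C10=C11 alkene under reagent control to give the (10R)-oxirane, while the hindered 1,1-disubstituted alkene and the electron-poor angelates react far more slowly.

Step 19
Reactants: 25 (1R,2R,3S,4S,6S)-4-[(3S)-4-[(2R)-3,3-dimethyloxiran-2-yl]-3-{[(2Z)-2-methylbut-2-enoyl]oxy}but-1-en-2-yl]-2-hydroxy-1-methyl-7-oxabicyclo[4.1.0]heptan-3-yl (2Z)-2-methylbut-2-enoate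
Product: 26 (1S,3S,4S,6S)-4-[(3S)-4-[(2R)-3,3-dimethyloxiran-2-yl]-3-{[(2Z)-2-methylbut-2-enoyl]oxy}but-1-en-2-yl]-1-methyl-2-oxo-7-oxabicyclo[4.1.0]heptan-3-yl (2Z)-2-methylbut-2-enoate (CNP0247177.2)
Conditions: Dess–Martin periodinane, NaHCO3, CH2Cl2, 0 °C to rt
Reagents that add atoms: none
Why: Dess–Martin oxidation converts the C2 carbinol, whose relay function is finished, into the ketone under buffered conditions that should not epimerise C3 or open the oxiranes.

**Compound list**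

1 | methyl 3,4-O-isopropylidene-L-threonate, methyl (2R)-2-[(4S)-2,2-dimethyl-1,3-dioxolan-4-yl]-2-hydroxyacetate | COC(=O)[C@H](O)[C@@H]1COC(C)(C)O1 | starting material
2 | methyl (2R)-2-(tert-butyldimethylsilyloxy)-2-[(4S)-2,2-dimethyl-1,3-dioxolan-4-yl]acetate | COC(=O)[C@H](O[Si](C)(C)C(C)(C)C)[C@@H]1COC(C)(C)O1 | intermediate
3 | (2R)-2-(tert-butyldimethylsilyloxy)-2-[(4S)-2,2-dimethyl-1,3-dioxolan-4-yl]-N-methoxy-N-methylacetamide | CON(C)C(=O)[C@H](O[Si](C)(C)C(C)(C)C)[C@@H]1COC(C)(C)O1 | intermediate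
4 | (1R)-1-(tert-butyldimethylsilyloxy)-1-[(4S)-2,2-dimethyl-1,3-dioxolan-4-yl]propan-2-one | CC(=O)[C@H](O[Si](C)(C)C(C)(C)C)[C@@H]1COC(C)(C)O1 | intermediate
5 | (3-bromopropoxy)(tert-butyl)dimethylsilane | CC(C)(C)[Si](C)(C)OCCCBr | starting material
6 | [3-(tert-butyldimethylsilyloxy)propyl]triphenylphosphonium bromide | CC(C)(C)[Si](C)(C)OCCC[P+](c1ccccc1)(c1ccccc1)c1ccccc1.[Br-] | intermediate
7 | [3-(tert-butyldimethylsilyloxy)propylidene]triphenylphosphorane | CC(C)(C)[Si](C)(C)OCCC=P(c1ccccc1)(c1ccccc1)c1ccccc1 | intermediate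
8 | (4S)-4-[(1S,2Z)-1,5-bis(tert-butyldimethylsilyloxy)-2-methylpent-2-en-1-yl]-2,2-dimethyl-1,3-dioxolane | CC(C)(C)[Si](C)(C)OCC/C=C(/C)[C@H](O[Si](C)(C)C(C)(C)C)[C@@H]1COC(C)(C)O1 | intermediate
9 | (3Z,5S)-5-(tert-butyldimethylsilyloxy)-5-[(4S)-2,2-dimethyl-1,3-dioxolan-4-yl]-4-methylpent-3-en-1-ol | OCC/C=C(/C)[C@H](O[Si](C)(C)C(C)(C)C)[C@@H]1COC(C)(C)O1 | intermediate
10 | (4S)-4-[(1S,2Z)-1-(tert-butyldimethylsilyloxy)-5-iodo-2-methylpent-2-en-1-yl]-2,2-dimethyl-1,3-dioxolane | ICC/C=C(/C)[C@H](O[Si](C)(C)C(C)(C)C)[C@@H]1COC(C)(C)O1 | intermediate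
11 | {(3Z,5S)-5-(tert-butyldimethylsilyloxy)-5-[(4S)-2,2-dimethyl-1,3-dioxolan-4-yl]-4-methylpent-3-en-1-yl}triphenylphosphonium iodide | [I-].c1ccc(cc1)[P+](c1ccccc1)(c1ccccc1)CC/C=C(/C)[C@H](O[Si](C)(C)C(C)(C)C)[C@@H]1COC(C)(C)O1 | intermediate
12 | methyl (2S)-oxirane-2-carboxylate (methyl (S)-glycidate) | COC(=O)[C@@H]1CO1 | starting material
13 | methyl (2S)-2-hydroxy-5-methylhex-4-enoate | COC(=O)[C@@H](O)CC=C(C)C | intermediate
14 | methyl (2S)-5-methyl-2-(triethylsilyloxy)hex-4-enoate | COC(=O)[C@@H](O[Si](CC)(CC)CC)CC=C(C)C | intermediate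
15 | (2S)-N-methoxy-N,5-dimethyl-2-(triethylsilyloxy)hex-4-enamide | CON(C)C(=O)[C@@H](O[Si](CC)(CC)CC)CC=C(C)C | intermediate
16 | (3S)-6-methyl-3-(triethylsilyloxy)hept-5-en-2-one | CC(=O)[C@@H](O[Si](CC)(CC)CC)CC=C(C)C | intermediate
17 | {(3Z,5S)-5-(tert-butyldimethylsilyloxy)-5-[(4S)-2,2-dimethyl-1,3-dioxolan-4-yl]-4-methylpent-3-en-1-ylidene}triphenylphosphorane | c1ccc(cc1)P(c1ccccc1)(c1ccccc1)=CC/C=C(/C)[C@H](O[Si](C)(C)C(C)(C)C)[C@@H]1COC(C)(C)O1 | intermediate
18 | (4S)-4-[(1S,2Z,5Z,7S)-1-(tert-butyldimethylsilyloxy)-2,6,10-trimethyl-7-(triethylsilyloxy)undeca-2,5,9-trien-1-yl]-2,2-dimethyl-1,3-dioxolane | CC(C)=CC[C@H](O[Si](CC)(CC)CC)/C(C)=C\C/C=C(/C)[C@H](O[Si](C)(C)C(C)(C)C)[C@@H]1COC(C)(C)O1 | intermediate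
19 | (2S,3S,4Z,7Z,9S)-3-(tert-butyldimethylsilyloxy)-4,8,12-trimethyltrideca-4,7,11-triene-1,2,9-triol | CC(C)=CC[C@H](O)/C(C)=C\C/C=C(/C)[C@H](O[Si](C)(C)C(C)(C)C)[C@@H](O)CO | intermediate
20 | (2S,3Z,6Z,8S)-2-(tert-butyldimethylsilyloxy)-8-hydroxy-3,7,11-trimethyldodeca-3,6,10-trienal | O=C[C@@H](O[Si](C)(C)C(C)(C)C)/C(C)=C\C/C=C(/C)[C@@H](O)CC=C(C)C | intermediate
21 | (1S,2S,6S)-2-(tert-butyldimethylsilyloxy)-6-[(3S)-3-hydroxy-6-methylhepta-1,5-dien-2-yl]-3-methylcyclohex-3-en-1-ol (all-trans at C2, C3, C4 of the target numbering) | C=C([C@H](CC=C(C)C)O)[C@@H]1CC=C(C)[C@H](O[Si](C)(C)C(C)(C)C)[C@H]1O | intermediate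
22 | (1S,2S,6S)-2-(tert-butyldimethylsilyloxy)-3-methyl-6-[(3S)-6-methyl-3-{[(2Z)-2-methylbut-2-enoyl]oxy}hepta-1,5-dien-2-yl]cyclohex-3-en-1-yl (2Z)-2-methylbut-2-enoate | C=C([C@H](CC=C(C)C)OC(=O)/C(C)=C\C)[C@@H]1CC=C(C)[C@H](O[Si](C)(C)C(C)(C)C)[C@H]1OC(=O)/C(C)=C\C | intermediate
23 | (1S,2S,6S)-2-hydroxy-3-methyl-6-[(3S)-6-methyl-3-{[(2Z)-2-methylbut-2-enoyl]oxy}hepta-1,5-dien-2-yl]cyclohex-3-en-1-yl (2Z)-2-methylbut-2-enoate | C=C([C@H](CC=C(C)C)OC(=O)/C(C)=C\C)[C@@H]1CC=C(C)[C@H](O)[C@H]1OC(=O)/C(C)=C\C | intermediate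
24 | (1R,2R,3S,4S,6S)-2-hydroxy-1-methyl-4-[(3S)-6-methyl-3-{[(2Z)-2-methylbut-2-enoyl]oxy}hepta-1,5-dien-2-yl]-7-oxabicyclo[4.1.0]heptan-3-yl (2Z)-2-methylbut-2-enoate (oxirane cis to the C2 hydroxyl and to the C4 side chain) | C=C([C@H](CC=C(C)C)OC(=O)/C(C)=C\C)[C@@H]1C[C@@H]2O[C@]2(C)[C@H](O)[C@H]1OC(=O)/C(C)=C\C | intermediate
25 | (1R,2R,3S,4S,6S)-4-[(3S)-4-[(2R)-3,3-dimethyloxiran-2-yl]-3-{[(2Z)-2-methylbut-2-enoyl]oxy}but-1-en-2-yl]-2-hydroxy-1-methyl-7-oxabicyclo[4.1.0]heptan-3-yl (2Z)-2-methylbut-2-enoate | C=C([C@H](C[C@H]1OC1(C)C)OC(=O)/C(C)=C\C)[C@@H]1C[C@@H]2O[C@]2(C)[C@H](O)[C@H]1OC(=O)/C(C)=C\C | intermediate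
26 | (1S,3S,4S,6S)-4-[(3S)-4-[(2R)-3,3-dimethyloxiran-2-yl]-3-{[(2Z)-2-methylbut-2-enoyl]oxy}but-1-en-2-yl]-1-methyl-2-oxo-7-oxabicyclo[4.1.0]heptan-3-yl (2Z)-2-methylbut-2-enoate (CNP0247177.2) | C=C([C@H](C[C@H]1OC1(C)C)OC(=O)/C(C)=C\C)[C@@H]1C[C@@H]2O[C@]2(C)C(=O)[C@H]1OC(=O)/C(C)=C\C | target

**Step count and risks**

Total step count: 19. Longest linear sequence: 15 steps (1 to 26 through steps 1, 2, 4–7 and 11–19).

Steps most likely to fail:

1. Step 14 (carbonyl-ene ring closure). The aluminium alkoxide at C8 and chloride from the reagent may intercept the developing C7 cation (Prins-type capture instead of hydrogen transfer). Relay from C2 may also erode if the silyloxy group escapes to the pseudo-axial position. The fallback masks the hydroxyl and replaces the stoichiometric aluminium reagent by a chloride-free catalytic promoter. It sets out from 20: silylation with TESCl and imidazole in CH2Cl2 should give the C8 triethylsilyl ether (2S,3Z,6Z,8S)-2-(tert-butyldimethylsilyloxy)-3,7,11-trimethyl-8-(triethylsilyloxy)dodeca-3,6,10-trienal F1. Catalytic Sc(OTf)3 in CH2Cl2 at −78 °C should then effect the same carbonyl-ene closure to the silyl-protected cyclohexenol (1S,2S,6S)-2-(tert-butyldimethylsilyloxy)-3-methyl-6-[(3S)-6-methyl-3-(triethylsilyloxy)hepta-1,5-dien-2-yl]cyclohex-3-en-1-ol F2. Brief AcOH–THF–H2O treatment at room temperature removes only the TES ether, and the fallback comes back to the route at 21.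

2. Step 15 (double angeloylation). The angeloyl group may isomerise to the tigloyl group during activation, and acylation of the hindered C3 hydroxyl next to the silyl ether may stall. The fallback builds the (Z)-acyl groups on the substrate instead of transferring them. It sets out from 21: DCC/DMAP esterification with 2-[bis(2,2,2-trifluoroethoxy)phosphoryl]propanoic acid should give the C3,C8-bis{2-[bis(2,2,2-trifluoroethoxy)phosphoryl]propanoate} of 21 F3 (mixture of epimers at the two phosphonate carbons). A double Still–Gennari olefination (KN(SiMe3)2, 18-crown-6, THF, −78 °C, acetaldehyde) should then form both (Z)-2-methylbut-2-enoates, and the fallback comes back to the route at 22.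

3. Step 17 (hydroxyl-directed epoxidation). Oxygen transfer may be slow because the C2 hydroxyl is held pseudo-equatorial, so that oxidation of the allylic alcohol to the enone competes. The fallback reorders the two epoxidations and uses a hydrogen-bond-directed peracid. It sets out from 22: Shi epoxidation (same ketone, KHSO5, buffered) of the prenyl alkene, with the ring alkene shielded by the silyl ether, should give the 10,11-epoxide (1S,2S,6S)-2-(tert-butyldimethylsilyloxy)-6-[(3S)-4-[(2R)-3,3-dimethyloxiran-2-yl]-3-{[(2Z)-2-methylbut-2-enoyl]oxy}but-1-en-2-yl]-3-methylcyclohex-3-en-1-yl (2Z)-2-methylbut-2-enoate F4. Desilylation with Bu4NF buffered with AcOH in THF should give the allylic alcohol (1S,2S,6S)-6-[(3S)-4-[(2R)-3,3-dimethyloxiran-2-yl]-3-{[(2Z)-2-methylbut-2-enoyl]oxy}but-1-en-2-yl]-2-hydroxy-3-methylcyclohex-3-en-1-yl (2Z)-2-methylbut-2-enoate F5. Henbest epoxidation with m-CPBA and NaHCO3 in CH2Cl2 at 0 °C, syn to the C2 hydroxyl, then brings the fallback back to the route at 25.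

**Further compounds**

F1 | step 14 | (2S,3Z,6Z,8S)-2-(tert-butyldimethylsilyloxy)-3,7,11-trimethyl-8-(triethylsilyloxy)dodeca-3,6,10-trienal | O=C[C@@H](O[Si](C)(C)C(C)(C)C)/C(C)=C\C/C=C(/C)[C@@H](O[Si](CC)(CC)CC)CC=C(C)C
F2 | step 14 | (1S,2S,6S)-2-(tert-butyldimethylsilyloxy)-3-methyl-6-[(3S)-6-methyl-3-(triethylsilyloxy)hepta-1,5-dien-2-yl]cyclohex-3-en-1-ol | C=C([C@H](CC=C(C)C)O[Si](CC)(CC)CC)[C@@H]1CC=C(C)[C@H](O[Si](C)(C)C(C)(C)C)[C@H]1O
F3 | step 15 | (1S,2S,6S)-2-(tert-butyldimethylsilyloxy)-3-methyl-6-[(3S)-6-methyl-3-({2-[bis(2,2,2-trifluoroethoxy)phosphoryl]propanoyl}oxy)hepta-1,5-dien-2-yl]cyclohex-3-en-1-yl 2-[bis(2,2,2-trifluoroethoxy)phosphoryl]propanoate | C=C([C@H](CC=C(C)C)OC(=O)C(C)P(=O)(OCC(F)(F)F)OCC(F)(F)F)[C@@H]1CC=C(C)[C@H](O[Si](C)(C)C(C)(C)C)[C@H]1OC(=O)C(C)P(=O)(OCC(F)(F)F)OCC(F)(F)F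
F4 | step 17 | (1S,2S,6S)-2-(tert-butyldimethylsilyloxy)-6-[(3S)-4-[(2R)-3,3-dimethyloxiran-2-yl]-3-{[(2Z)-2-methylbut-2-enoyl]oxy}but-1-en-2-yl]-3-methylcyclohex-3-en-1-yl (2Z)-2-methylbut-2-enoate | C=C([C@H](C[C@H]1OC1(C)C)OC(=O)/C(C)=C\C)[C@@H]1CC=C(C)[C@H](O[Si](C)(C)C(C)(C)C)[C@H]1OC(=O)/C(C)=C\C
F5 | step 17 | (1S,2S,6S)-6-[(3S)-4-[(2R)-3,3-dimethyloxiran-2-yl]-3-{[(2Z)-2-methylbut-2-enoyl]oxy}but-1-en-2-yl]-2-hydroxy-3-methylcyclohex-3-en-1-yl (2Z)-2-methylbut-2-enoate | C=C([C@H](C[C@H]1OC1(C)C)OC(=O)/C(C)=C\C)[C@@H]1CC=C(C)[C@H](O)[C@H]1OC(=O)/C(C)=C\C
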